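**Retrosynthetic overview**
- The target is a C2-symmetric 22-membered [7.7]paracyclophane. The four phenols, the two carbamates and the two CHCl2 groups are unmasked or installed last, on the saturated macrocycle: MOM removal, carbamoylation of the two benzylic carbinols, and aldehyde → hydrazone → CHCl2.
- The strategy rests on the four contiguous CH2 groups in each bridge, between the CH(CH3) carbon and the benzylic CH that carries the dichlorobutyl chain. They are read as a buta-1,3-diyne whose two propargylic carbons are these two stereocentres.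
- The macrocycle is the only ring made (the resorcinol ring is bought). It is closed by head-to-tail cyclodimerisation of one monomer carrying a terminal alkyne and a 1-bromoalkyne, which forms two C(sp)–C(sp) bonds; hydrogenation then gives the two (CH2)4 tethers.
- Monomer: an Evans syn aldol on the aryl aldehyde sets the carbinol and CH(CH3) carbons, and the imide carbonyl carbon becomes the bromoalkyne. The benzylic stereocentre comes from a sparteine-mediated lithiation–borylation followed by a stereoretentive Zweifel-type alkynylation.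

Key step: step 17

Assumption: (+)-sparteine is taken as purchasable in enantiopure form, and organolithium steps are quenched with water, so lithium not bound as a halide ends as LiOH.

**Route**

Step 1
Reactants: 1 3,5-dihydroxybenzaldehyde
Product: 2 3,5-bis(methoxymethoxy)benzaldehyde
Conditions: MOMCl, iPr2NEt, CH2Cl2, 0 °C → rt
Reagents that add atoms: chloromethyl methyl ether COCCl
Why: Double O-alkylation of the phenols (acetal-type protection) should give the bis-MOM ether, which later directs ortho-lithiation and survives base, hydride, fluoride and hydrogenation.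

Step 2
Reactants: 2 3,5-bis(methoxymethoxy)benzaldehyde
Product: 3 1-(dimethoxymethyl)-3,5-bis(methoxymethoxy)benzene
Conditions: HC(OMe)3, MeOH, PPTS (cat.), rt; Et3N quench
Reagents that add atoms: trimethyl orthoformate COC(OC)OC; methanol CO
Why: Acid-catalysed acetalisation with the orthoformate as water scavenger should mask the aldehyde against n-BuLi, PPTS being too weak to cleave the aryl MOM ethers.

Step 3
Reactants: 3 1-(dimethoxymethyl)-3,5-bis(methoxymethoxy)benzene
Product: 5 2-[4-(dimethoxymethyl)-2,6-bis(methoxymethoxy)phenyl]-4,4,5,5-tetramethyl-1,3,2-dioxaborolane, via aryllithium 4 (not isolated)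
Conditions: n-BuLi, TMEDA, THF, 0 °C; iPrOBpin, −78 °C → rt
Reagents that add atoms: 2-isopropoxy-4,4,5,5-tetramethyl-1,3,2-dioxaborolane CC(C)OB1OC(C)(C)C(C)(C)O1
Why: Directed ortho-metalation should occur at the C–H flanked by both OMOM groups (double chelation), and the aryllithium is borylated by displacement of isopropoxide from boron.

Step 4
Reactants: 6 pentane-1,5-diol
Product: 7 5-(tert-butyldimethylsilyloxy)pentan-1-ol
Conditions: NaH (1 equiv), THF, 0 °C → rt; TBSCl (1 equiv)
Reagents that add atoms: tert-butyldimethylsilyl chloride CC(C)(C)[Si](C)(C)Cl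
Why: Silylation of the sparingly soluble monosodium alkoxide should stop at the mono-TBS ether (statistical desymmetrisation of a symmetrical diol).

Step 5
Reactants: 7 5-(tert-butyldimethylsilyloxy)pentan-1-ol
Product: 8 5-(tert-butyldimethylsilyloxy)pentyl N,N-diisopropylcarbamate
Conditions: iPr2NCOCl, Et3N, CH2Cl2, reflux
Reagents that add atoms: N,N-diisopropylcarbamoyl chloride CC(C)N(C(C)C)C(Cl)=O
Why: O-Carbamoylation (acyl substitution) installs the hindered carbamate that directs α-lithiation and later serves as the leaving group in the 1,2-metalate shift.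

Step 6
Reactants: 8 5-(tert-butyldimethylsilyloxy)pentyl N,N-diisopropylcarbamate; 5 aryl pinacol boronate
Product: 11 (S)-2-{5-(tert-butyldimethylsilyloxy)-1-[4-(dimethoxymethyl)-2,6-bis(methoxymethoxy)phenyl]pentyl}-4,4,5,5-tetramethyl-1,3,2-dioxaborolane, via lithiated carbamate 9 (not isolated), via boronate complex 10 (not isolated)
Conditions: s-BuLi, (+)-sparteine, Et2O, −78 °C, 5 h; 5 in Et2O, −78 °C; MgBr2·OEt2, −78 °C → reflux
Reagents that add atoms: none
Why: Asymmetric lithiation–borylation: (+)-sparteine/s-BuLi should remove the pro-R proton to give the configurationally stable (R)-lithio carbamate, which is borylated with retention and then undergoes 1,2-shift of the electron-rich aryl group with inversion (MgBr2 assisting carbamate departure), so the (S)-boronate is expected.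

Step 7
Reactants: 11 (S)-benzylic pinacol boronate
Product: 14 (S)-2-bromo-7-(tert-butyldimethylsilyloxy)-3-[4-(dimethoxymethyl)-2,6-bis(methoxymethoxy)phenyl]hept-1-ene, via bromovinyl boronate complex 12 (not isolated), via iodo boronic ester 13 (not isolated)
Conditions: vinyl bromide, LiN(iPr)2, THF, −78 °C; I2, MeOH, −78 °C; NaOMe, MeOH, −78 °C → rt
Reagents that add atoms: vinyl bromide C=CBr
Why: Zweifel-type olefination: 1-bromovinyllithium formed in the presence of 11 is captured as the boronate complex, iodine triggers 1,2-migration of the benzylic carbon with retention, and methoxide-induced anti elimination of boron and iodide should give the 2-bromoalkene with the stereocentre unchanged.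

Step 8
Reactants: 14 (S)-2-bromoalkene
Product: 16 (S)-7-(tert-butyldimethylsilyloxy)-3-[4-(dimethoxymethyl)-2,6-bis(methoxymethoxy)phenyl]-1-(trimethylsilyl)hept-1-yne, via lithium acetylide 15 (not isolated)
Conditions: LiN(iPr)2 (3 equiv), THF, −78 → −20 °C; TMSCl, −78 °C → rt
Reagents that add atoms: chlorotrimethylsilane C[Si](C)(C)Cl
Why: Base-mediated 1,2-dehydrobromination of the vinyl bromide should give the alkyne (the benzylic C–H is shielded by the two ortho MOM ethers), and the acetylide is C-silylated in the same flask because a free alkyne would later be deprotonated by the amide base and could exchange bromine with the bromoalkyne.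

Step 9
Reactants: 16 (S)-TMS-alkyne dimethyl acetal
Product: 17 4-[(S)-7-(tert-butyldimethylsilyloxy)-1-(trimethylsilyl)hept-1-yn-3-yl]-3,5-bis(methoxymethoxy)benzaldehyde
Conditions: PPTS (cat.), acetone/H2O, rt
Reagents that add atoms: water O
Why: Mild acid-catalysed acetal hydrolysis should free the aldehyde, the dimethyl acetal of an electron-rich benzaldehyde being far more labile than the MOM ethers, the TBS ether or the alkynylsilane.

Step 10
Reactants: 18 (R)-4-benzyl-3-propionyloxazolidin-2-one; 17 aryl aldehyde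
Product: 21 (R)-4-benzyl-3-[(2R,3R)-3-{4-[(S)-7-(tert-butyldimethylsilyloxy)-1-(trimethylsilyl)hept-1-yn-3-yl]-3,5-bis(methoxymethoxy)phenyl}-3-hydroxy-2-methylpropanoyl]oxazolidin-2-one, via boron enolate 19 (not isolated), via boron aldolate 20 (not isolated)
Conditions: 18, Bu2BOTf, iPr2NEt, CH2Cl2, −78 → 0 °C; 17, −78 → 0 °C; pH 7 buffer, MeOH, H2O2, 0 °C
Reagents that add atoms: none
Why: Evans syn aldol: the (Z)-dibutylboron enolate reacts through a Zimmerman–Traxler chair on the face opposite the benzyl group of the (R)-auxiliary, which should set the (2R,3R) syn carbinol/methyl pair, the remote benzylic centre having no influence.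

Step 11
Reactants: 21 syn aldol adduct
Product: 22 (R)-4-benzyl-3-[(2R,3R)-3-(tert-butyldimethylsilyloxy)-3-{4-[(S)-7-(tert-butyldimethylsilyloxy)-1-(trimethylsilyl)hept-1-yn-3-yl]-3,5-bis(methoxymethoxy)phenyl}-2-methylpropanoyl]oxazolidin-2-one
Conditions: TBSOTf, 2,6-lutidine, CH2Cl2, −78 → 0 °C
Reagents that add atoms: tert-butyldimethylsilyl trifluoromethanesulfonate CC(C)(C)[Si](C)(C)OS(=O)(=O)C(F)(F)F
Why: Silylation of the hindered secondary alcohol with the silyl triflate blocks retro-aldol and gives a benzylic ether robust enough to reach the carbamoylation stage.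

Step 12
Reactants: 22 silylated imide
Product: 23 (2S,3R)-3-(tert-butyldimethylsilyloxy)-3-{4-[(S)-7-(tert-butyldimethylsilyloxy)-1-(trimethylsilyl)hept-1-yn-3-yl]-3,5-bis(methoxymethoxy)phenyl}-2-methylpropan-1-ol
Conditions: LiBH4, MeOH (1 equiv), THF, 0 °C
Reagents that add atoms: none
Why: Reductive cleavage of the N-acyl oxazolidinone (hydride attack at the exocyclic carbonyl) should give the primary alcohol and release the auxiliary without touching the alkynylsilane or the silyl ethers.

Step 13
Reactants: 23 primary alcohol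
Product: 24 (2R,3R)-3-(tert-butyldimethylsilyloxy)-3-{4-[(S)-7-(tert-butyldimethylsilyloxy)-1-(trimethylsilyl)hept-1-yn-3-yl]-3,5-bis(methoxymethoxy)phenyl}-2-methylpropanal
Conditions: Dess–Martin periodinane, NaHCO3, CH2Cl2, 0 °C → rt; used crude
Reagents that add atoms: none
Why: Buffered Dess–Martin oxidation should give the α-methyl aldehyde under near-neutral conditions that do not epimerise it.

Step 14
Reactants: 24 α-methyl aldehyde
Product: 25 (3S,4R)-1,1-dibromo-4-(tert-butyldimethylsilyloxy)-4-{4-[(S)-7-(tert-butyldimethylsilyloxy)-1-(trimethylsilyl)hept-1-yn-3-yl]-3,5-bis(methoxymethoxy)phenyl}-3-methylbut-1-ene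
Conditions: CBr4, PPh3, Et3N, CH2Cl2, 0 °C
Reagents that add atoms: carbon tetrabromide BrC(Br)(Br)Br
Why: Ramirez dibromoolefination (Wittig-type reaction of the dibromomethylene ylide, first stage of the Corey–Fuchs sequence) adds the one carbon needed, Et3N buffering the medium so that the MOM and TBS ethers and the α-stereocentre are preserved.

Step 15
Reactants: 25 1,1-dibromoalkene
Product: 26 (3S,4R)-1-bromo-4-(tert-butyldimethylsilyloxy)-4-{4-[(S)-7-(tert-butyldimethylsilyloxy)-1-(trimethylsilyl)hept-1-yn-3-yl]-3,5-bis(methoxymethoxy)phenyl}-3-methylbut-1-yne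
Conditions: NaN(SiMe3)2, THF, −78 °C
Reagents that add atoms: none
Why: E2 dehydrobromination of the 1,1-dibromoalkene by a hindered amide base that does not undergo halogen–metal exchange should stop at the 1-bromoalkyne, the silyl cap keeping the other alkyne out of acid–base and bromine-transfer chemistry.

Step 16
Reactants: 26 silylated bromoalkyne
Product: 27 (3S,4R)-1-bromo-4-(tert-butyldimethylsilyloxy)-4-{4-[(R)-7-(tert-butyldimethylsilyloxy)hept-1-yn-3-yl]-3,5-bis(methoxymethoxy)phenyl}-3-methylbut-1-yne (benzylic descriptor changes by CIP priority only)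
Conditions: K2CO3, MeOH/THF, 0 °C → rt
Reagents that add atoms: none
Why: Base-catalysed methanolysis of the C(sp)–Si bond (protodesilylation) is selective over the O–TBS ethers and the C(sp)–Br bond and should free the terminal alkyne just before the coupling.

Step 17
Reactants: 27 bromoalkyne/terminal alkyne monomer (two molecules)
Product: 29 macrocyclic bis(buta-1,3-diyne) [7.7]paracyclophane (tetra-MOM ether and tetra-TBS ether; per half carbinol R and CH(CH3) S and benzylic R), via linear head-to-tail dimer 28 (not isolated)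
Conditions: CuCl (30 mol%), NH2OH·HCl, n-BuNH2, degassed THF/MeOH, rt; 27 added by syringe pump over 24 h to about 1 mM final concentration
Reagents that add atoms: none
Why: Cadiot–Chodkiewicz coupling: the terminal alkyne of one molecule of 27 is converted by CuCl and the amine into a copper acetylide, which adds oxidatively across the C(sp)–Br bond of a second molecule to a trivalent copper bis(alkynyl) species that reductively eliminates the 1,3-diyne and returns monovalent copper, NH2OH·HCl keeping the metal reduced so that oxidative alkyne homocoupling is suppressed. The closest known reaction type is the copper-catalysed bromoalkyne/terminal alkyne coupling in its intramolecular, macrocycle-forming version, together with Glaser–Eglinton cyclodimerisations of diynes to diyne-bridged cyclophanes. The first coupling gives the linear dimer 28, and the same event within 28 then closes the 22-membered ring end to end by joining its free alkyne carbon next to the benzylic CH to its bromoalkyne carbon next to the CH(CH3) group. No stereocentre is formed, and the six existing ones are propargylic or carbinol methines that the amine base is not expected to epimerise. The step needs hetero- over homo-coupling, which is secured because each monomer holds exactly one bromoalkyne and one terminal alkyne so that every productive union is head to tail; it also needs cyclodimer over monomer ring or oligomer: a seven-atom para bridge cannot hold a linear diyne, so 27 cannot close on itself, whereas in 28 two arene rods and two diyne rods with tetrahedral corners can meet with little strain, and slow addition at high dilution holds back chain growth.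

Step 18
Reactants: 29 macrocyclic bis(1,3-diyne)
Product: 30 saturated [7.7]paracyclophane (tetra-MOM ether and tetra-TBS ether; per half carbinol R and CH(CH3) S and benzylic S)
Conditions: H2 (1 atm), Pd/C, EtOAc, rt
Reagents that add atoms: none
Why: Exhaustive heterogeneous hydrogenation of the four alkynes should turn each diyne rod into a (CH2)4 tether; no C–Cl bond is present yet, the neutral solvent spares the MOM and silyl ethers, and no stereocentre lies on a carbon that is reduced.

Step 19
Reactants: 30 saturated tetra-TBS macrocycle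
Product: 31 macrocyclic diol with two 4-hydroxybutyl chains (benzylic TBS ethers and MOM ethers retained)
Conditions: CSA (cat.), MeOH/CH2Cl2, 0 °C
Reagents that add atoms: none
Why: Acid-catalysed methanolysis is much faster for the unhindered primary TBS ethers than for the hindered benzylic secondary ones, so the two side-chain alcohols should be freed selectively.

Step 20
Reactants: 31 macrocyclic diol
Product: 32 macrocyclic dialdehyde with two 4-oxobutyl chains
Conditions: Dess–Martin periodinane, NaHCO3, CH2Cl2, rt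
Reagents that add atoms: none
Why: Buffered Dess–Martin oxidation should convert both primary alcohols into aldehydes without over-oxidation or ether cleavage.

Step 21
Reactants: 32 macrocyclic dialdehyde
Product: 33 macrocyclic bis(hydrazone)
Conditions: N2H4·H2O (excess), MeOH/THF, 4 Å MS, rt; concentrated and used crude
Reagents that add atoms: hydrazine (as monohydrate) NN
Why: Condensation of the aldehydes with excess hydrazine over sieves should give the N-unsubstituted hydrazones while holding back azine formation.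

Step 22
Reactants: 33 macrocyclic bis(hydrazone)
Product: 34 macrocyclic bis(gem-dichloride) with two 4,4-dichlorobutyl chains
Conditions: CuCl2, Et3N, MeOH, rt
Reagents that add atoms: copper dichloride Cl[Cu]Cl
Why: Oxidative gem-dichlorination of hydrazones with CuCl2/Et3N (oxidation by divalent copper to a diazo species, then double chlorination with loss of N2) should turn each CH=N–NH2 into CHCl2 under conditions mild enough for the MOM and TBS ethers.

Step 23
Reactants: 34 macrocyclic bis(gem-dichloride)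
Product: 35 macrocyclic benzylic diol (MOM ethers retained)
Conditions: Bu4NF, AcOH, THF, rt → 45 °C
Reagents that add atoms: none
Why: Fluoride-mediated desilylation, buffered with acetic acid so that basic fluoride does not dehydrochlorinate the CHCl2 groups, should free the two benzylic carbinols.

Step 24
Reactants: 35 macrocyclic benzylic diol
Product: 37 bis-carbamate with the four phenols as MOM ethers, via bis(trichloroacetylcarbamate) 36 (not isolated)
Conditions: Cl3CC(O)NCO, CH2Cl2, 0 °C; K2CO3, MeOH, rt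
Reagents that add atoms: trichloroacetyl isocyanate O=C=NC(=O)C(Cl)(Cl)Cl
Why: Addition of the hindered secondary alcohols to the highly electrophilic acyl isocyanate followed by mild methanolysis of the trichloroacetyl group should give the primary carbamates, the phenols being still masked so that only the carbinols react.

Step 25
Reactants: 37 tetra-MOM bis-carbamate
Product: 38 CNP0205627.1
Conditions: HCl (1.25 M in MeOH), rt
Reagents that add atoms: none
Why: Acid-catalysed acetal exchange should remove the four aryl MOM ethers as dimethoxymethane, while the benzylic carbamates resist ionisation because both ring oxygens are meta to the carbinol carbon.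

**Compound list**
1 | 3,5-dihydroxybenzaldehyde | O=Cc1cc(O)cc(O)c1 | starting material
2 | 3,5-bis(methoxymethoxy)benzaldehyde | O=Cc1cc(OCOC)cc(OCOC)c1 | intermediate
3 | 1-(dimethoxymethyl)-3,5-bis(methoxymethoxy)benzene | COCOc1cc(C(OC)OC)cc(OCOC)c1 | intermediate
4 | [4-(dimethoxymethyl)-2,6-bis(methoxymethoxy)phenyl]lithium | [Li]c1c(OCOC)cc(C(OC)OC)cc1OCOC | intermediate (not isolated)
5 | 2-[4-(dimethoxymethyl)-2,6-bis(methoxymethoxy)phenyl]-4,4,5,5-tetramethyl-1,3,2-dioxaborolane | COCOc1cc(C(OC)OC)cc(OCOC)c1B2OC(C)(C)C(C)(C)O2 | intermediate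
6 | pentane-1,5-diol | OCCCCCO | starting material
7 | 5-(tert-butyldimethylsilyloxy)pentan-1-ol | OCCCCCO[Si](C)(C)C(C)(C)C | intermediate
8 | 5-(tert-butyldimethylsilyloxy)pentyl N,N-diisopropylcarbamate | CC(C)N(C(C)C)C(=O)OCCCCCO[Si](C)(C)C(C)(C)C | intermediate
9 | (R)-1-lithio-5-(tert-butyldimethylsilyloxy)pentyl N,N-diisopropylcarbamate, as its (+)-sparteine complex | CC(C)N(C(C)C)C(=O)O[C@H]([Li])CCCCO[Si](C)(C)C(C)(C)C | intermediate (not isolated)
10 | lithium boronate complex of 9 and 5, (R) at the carbamate carbon | [Li+].CC(C)N(C(C)C)C(=O)O[C@@H](CCCCO[Si](C)(C)C(C)(C)C)[B-]1(OC(C)(C)C(C)(C)O1)c2c(OCOC)cc(C(OC)OC)cc2OCOC | intermediate (not isolated)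
11 | (S)-2-{5-(tert-butyldimethylsilyloxy)-1-[4-(dimethoxymethyl)-2,6-bis(methoxymethoxy)phenyl]pentyl}-4,4,5,5-tetramethyl-1,3,2-dioxaborolane | CC1(C)OB(OC1(C)C)[C@@H](CCCCO[Si](C)(C)C(C)(C)C)c2c(OCOC)cc(C(OC)OC)cc2OCOC | intermediate
12 | lithium (1-bromovinyl)boronate complex of 11 | [Li+].C=C(Br)[B-]1(OC(C)(C)C(C)(C)O1)[C@@H](CCCCO[Si](C)(C)C(C)(C)C)c2c(OCOC)cc(C(OC)OC)cc2OCOC | intermediate (not isolated)
13 | 2-[(3S)-2-bromo-7-(tert-butyldimethylsilyloxy)-3-aryl-1-iodoheptan-2-yl] pinacol boronate, both epimers at C2 (aryl as in 11) | ICC(Br)(B1OC(C)(C)C(C)(C)O1)[C@@H](CCCCO[Si](C)(C)C(C)(C)C)c2c(OCOC)cc(C(OC)OC)cc2OCOC | intermediate (not isolated)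
14 | (S)-2-bromo-7-(tert-butyldimethylsilyloxy)-3-[4-(dimethoxymethyl)-2,6-bis(methoxymethoxy)phenyl]hept-1-ene | C=C(Br)[C@@H](CCCCO[Si](C)(C)C(C)(C)C)c1c(OCOC)cc(C(OC)OC)cc1OCOC | intermediate
15 | lithium acetylide of (R)-7-(tert-butyldimethylsilyloxy)-3-[4-(dimethoxymethyl)-2,6-bis(methoxymethoxy)phenyl]hept-1-yne | [Li]C#C[C@@H](CCCCO[Si](C)(C)C(C)(C)C)c1c(OCOC)cc(C(OC)OC)cc1OCOC | intermediate (not isolated)
16 | (S)-7-(tert-butyldimethylsilyloxy)-3-[4-(dimethoxymethyl)-2,6-bis(methoxymethoxy)phenyl]-1-(trimethylsilyl)hept-1-yne | C[Si](C)(C)C#C[C@@H](CCCCO[Si](C)(C)C(C)(C)C)c1c(OCOC)cc(C(OC)OC)cc1OCOC | intermediate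
17 | 4-[(S)-7-(tert-butyldimethylsilyloxy)-1-(trimethylsilyl)hept-1-yn-3-yl]-3,5-bis(methoxymethoxy)benzaldehyde | C[Si](C)(C)C#C[C@@H](CCCCO[Si](C)(C)C(C)(C)C)c1c(OCOC)cc(C=O)cc1OCOC | intermediate
18 | (R)-4-benzyl-3-propionyloxazolidin-2-one | CCC(=O)N1[C@H](Cc2ccccc2)COC1=O | starting material
19 | dibutylboron (Z)-enolate of 18 | C/C=C(\OB(CCCC)CCCC)N1[C@H](Cc2ccccc2)COC1=O | intermediate (not isolated)
20 | dibutylboron aldolate of 21 | C[Si](C)(C)C#C[C@@H](CCCCO[Si](C)(C)C(C)(C)C)c1c(OCOC)cc(cc1OCOC)[C@H](OB(CCCC)CCCC)[C@@H](C)C(=O)N2[C@H](Cc3ccccc3)COC2=O | intermediate (not isolated)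
21 | (R)-4-benzyl-3-[(2R,3R)-3-{4-[(S)-7-(tert-butyldimethylsilyloxy)-1-(trimethylsilyl)hept-1-yn-3-yl]-3,5-bis(methoxymethoxy)phenyl}-3-hydroxy-2-methylpropanoyl]oxazolidin-2-one | C[Si](C)(C)C#C[C@@H](CCCCO[Si](C)(C)C(C)(C)C)c1c(OCOC)cc(cc1OCOC)[C@H](O)[C@@H](C)C(=O)N2[C@H](Cc3ccccc3)COC2=O | intermediate
22 | 3-O-TBS ether of 21, (2R,3R) | C[Si](C)(C)C#C[C@@H](CCCCO[Si](C)(C)C(C)(C)C)c1c(OCOC)cc(cc1OCOC)[C@H](O[Si](C)(C)C(C)(C)C)[C@@H](C)C(=O)N2[C@H](Cc3ccccc3)COC2=O | intermediate
23 | (2S,3R)-3-(tert-butyldimethylsilyloxy)-3-{4-[(S)-7-(tert-butyldimethylsilyloxy)-1-(trimethylsilyl)hept-1-yn-3-yl]-3,5-bis(methoxymethoxy)phenyl}-2-methylpropan-1-ol | C[Si](C)(C)C#C[C@@H](CCCCO[Si](C)(C)C(C)(C)C)c1c(OCOC)cc(cc1OCOC)[C@H](O[Si](C)(C)C(C)(C)C)[C@@H](C)CO | intermediate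
24 | (2R,3R)-3-(tert-butyldimethylsilyloxy)-3-{4-[(S)-7-(tert-butyldimethylsilyloxy)-1-(trimethylsilyl)hept-1-yn-3-yl]-3,5-bis(methoxymethoxy)phenyl}-2-methylpropanal | C[Si](C)(C)C#C[C@@H](CCCCO[Si](C)(C)C(C)(C)C)c1c(OCOC)cc(cc1OCOC)[C@H](O[Si](C)(C)C(C)(C)C)[C@@H](C)C=O | intermediate
25 | (3S,4R)-1,1-dibromo-4-(tert-butyldimethylsilyloxy)-4-{4-[(S)-7-(tert-butyldimethylsilyloxy)-1-(trimethylsilyl)hept-1-yn-3-yl]-3,5-bis(methoxymethoxy)phenyl}-3-methylbut-1-ene | C[Si](C)(C)C#C[C@@H](CCCCO[Si](C)(C)C(C)(C)C)c1c(OCOC)cc(cc1OCOC)[C@H](O[Si](C)(C)C(C)(C)C)[C@@H](C)C=C(Br)Br | intermediate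
26 | (3S,4R)-1-bromo-4-(tert-butyldimethylsilyloxy)-4-{4-[(S)-7-(tert-butyldimethylsilyloxy)-1-(trimethylsilyl)hept-1-yn-3-yl]-3,5-bis(methoxymethoxy)phenyl}-3-methylbut-1-yne | C[Si](C)(C)C#C[C@@H](CCCCO[Si](C)(C)C(C)(C)C)c1c(OCOC)cc(cc1OCOC)[C@H](O[Si](C)(C)C(C)(C)C)[C@@H](C)C#CBr | intermediate
27 | (3S,4R)-1-bromo-4-(tert-butyldimethylsilyloxy)-4-{4-[(R)-7-(tert-butyldimethylsilyloxy)hept-1-yn-3-yl]-3,5-bis(methoxymethoxy)phenyl}-3-methylbut-1-yne | C#C[C@@H](CCCCO[Si](C)(C)C(C)(C)C)c1c(OCOC)cc(cc1OCOC)[C@H](O[Si](C)(C)C(C)(C)C)[C@@H](C)C#CBr | intermediate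
28 | linear head-to-tail dimer of 27: one buta-1,3-diyne link, one free terminal alkyne at a benzylic CH and one 1-bromoalkyne at a CH(CH3) | C#C[C@@H](CCCCO[Si](C)(C)C(C)(C)C)c1c(OCOC)cc(cc1OCOC)[C@H](O[Si](C)(C)C(C)(C)C)[C@@H](C)C#CC#C[C@@H](CCCCO[Si](C)(C)C(C)(C)C)c2c(OCOC)cc(cc2OCOC)[C@H](O[Si](C)(C)C(C)(C)C)[C@@H](C)C#CBr | intermediate (not isolated)
29 | C2-symmetric 22-membered bis(buta-1,3-diyne) [7.7]paracyclophane; each bridge ArCH(OTBS)–CH(CH3)–C≡C–C≡C–CH[(CH2)4OTBS]Ar, each arene with two OMOM groups flanking the benzylic CH; per half carbinol R, CH(CH3) S, benzylic R | C[C@H]1C#CC#C[C@@H](CCCCO[Si](C)(C)C(C)(C)C)c2c(OCOC)cc(cc2OCOC)[C@H](O[Si](C)(C)C(C)(C)C)[C@@H](C)C#CC#C[C@@H](CCCCO[Si](C)(C)C(C)(C)C)c2c(OCOC)cc(cc2OCOC)[C@@H]1O[Si](C)(C)C(C)(C)C | intermediate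
30 | saturated [7.7]paracyclophane, tetra-MOM and tetra-TBS ether; per half carbinol R, CH(CH3) S, benzylic S | C[C@H]1CCCC[C@@H](CCCCO[Si](C)(C)C(C)(C)C)c2c(OCOC)cc(cc2OCOC)[C@H](O[Si](C)(C)C(C)(C)C)[C@@H](C)CCCC[C@@H](CCCCO[Si](C)(C)C(C)(C)C)c2c(OCOC)cc(cc2OCOC)[C@@H]1O[Si](C)(C)C(C)(C)C | intermediate
31 | saturated macrocycle with two 4-hydroxybutyl chains, benzylic OTBS and OMOM groups retained | C[C@H]1CCCC[C@@H](CCCCO)c2c(OCOC)cc(cc2OCOC)[C@H](O[Si](C)(C)C(C)(C)C)[C@@H](C)CCCC[C@@H](CCCCO)c2c(OCOC)cc(cc2OCOC)[C@@H]1O[Si](C)(C)C(C)(C)C | intermediate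
32 | macrocyclic dialdehyde with two 4-oxobutyl chains | C[C@H]1CCCC[C@@H](CCCC=O)c2c(OCOC)cc(cc2OCOC)[C@H](O[Si](C)(C)C(C)(C)C)[C@@H](C)CCCC[C@@H](CCCC=O)c2c(OCOC)cc(cc2OCOC)[C@@H]1O[Si](C)(C)C(C)(C)C | intermediate
33 | macrocyclic bis(hydrazone) of 32 | C[C@H]1CCCC[C@@H](CCCC=NN)c2c(OCOC)cc(cc2OCOC)[C@H](O[Si](C)(C)C(C)(C)C)[C@@H](C)CCCC[C@@H](CCCC=NN)c2c(OCOC)cc(cc2OCOC)[C@@H]1O[Si](C)(C)C(C)(C)C | intermediate
34 | macrocyclic bis(gem-dichloride) with two 4,4-dichlorobutyl chains, benzylic OTBS and OMOM groups retained | C[C@H]1CCCC[C@@H](CCCC(Cl)Cl)c2c(OCOC)cc(cc2OCOC)[C@H](O[Si](C)(C)C(C)(C)C)[C@@H](C)CCCC[C@@H](CCCC(Cl)Cl)c2c(OCOC)cc(cc2OCOC)[C@@H]1O[Si](C)(C)C(C)(C)C | intermediate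
35 | macrocyclic benzylic diol, tetra-MOM ether | C[C@H]1CCCC[C@@H](CCCC(Cl)Cl)c2c(OCOC)cc(cc2OCOC)[C@H](O)[C@@H](C)CCCC[C@@H](CCCC(Cl)Cl)c2c(OCOC)cc(cc2OCOC)[C@@H]1O | intermediate
36 | bis(N-trichloroacetyl carbamate) of 35 | C[C@H]1CCCC[C@@H](CCCC(Cl)Cl)c2c(OCOC)cc(cc2OCOC)[C@H](OC(=O)NC(=O)C(Cl)(Cl)Cl)[C@@H](C)CCCC[C@@H](CCCC(Cl)Cl)c2c(OCOC)cc(cc2OCOC)[C@@H]1OC(=O)NC(=O)C(Cl)(Cl)Cl | intermediate (not isolated)
37 | bis-carbamate, tetra-MOM ether | C[C@H]1CCCC[C@@H](CCCC(Cl)Cl)c2c(OCOC)cc(cc2OCOC)[C@H](OC(N)=O)[C@@H](C)CCCC[C@@H](CCCC(Cl)Cl)c2c(OCOC)cc(cc2OCOC)[C@@H]1OC(N)=O | intermediate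
38 | CNP0205627.1; per half carbinol R, CH(CH3) S, benzylic S | C[C@H]1CCCC[C@@H](CCCC(Cl)Cl)c2c(O)cc(cc2O)[C@H](OC(N)=O)[C@@H](C)CCCC[C@@H](CCCC(Cl)Cl)c2c(O)cc(cc2O)[C@@H]1OC(N)=O | target

**Totals**
Total step count: 25. Longest linear sequence: 23 steps (steps 1–3 and 6–25, from 3,5-dihydroxybenzaldehyde).

**Steps most likely to fail**

1. Step 17. Chain growth to linear oligomers may outrun ring closure of the dimer. Reductive homocoupling of bromoalkyne ends may also scramble the head-to-tail order, and both alkynes sit next to congested methines and may couple slowly. The fallback is a stepwise assembly that uses the intramolecular form of the coupling. It sets out from 25 and 26. Desilylation of 25 (K2CO3, MeOH) should give the terminal alkyne that still carries the dibromoalkene, F1. Cross-coupling of F1 with bromoalkyne 26 at ordinary concentration (CuCl, NH2OH·HCl, n-BuNH2) should give the linear dimer with a silylated alkyne at one end and a dibromoalkene at the other, F2. Elimination with NaN(SiMe3)2 at −78 °C should give the silylated bromoalkyne dimer F3, and K2CO3/MeOH then gives 28, now isolated. The fallback rejoins the route at 28, which is closed to 29 by intramolecular Cadiot–Chodkiewicz coupling at high dilution.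

2. Step 6. Capture of the lithiated carbamate by the aryl boronate, whose boron is flanked by two ortho MOM ethers, may be slow or reversible. The carbenoid could then decompose, or the enantiomeric purity could erode, before the 1,2-shift. The fallback forms the same boronate complex from the opposite direction. It sets out from 8 and from 3 (through aryllithium 4). Carbamate 8 is lithiated as before (s-BuLi, (+)-sparteine) and trapped with iPrOBpin to give the configurationally stable (R)-1-(pinacolboryl)-5-(tert-butyldimethylsilyloxy)pentyl N,N-diisopropylcarbamate F4. Aryllithium 4 is then added to F4 at −78 °C, so the strongly nucleophilic aryl metal attacks an unhindered boron and gives complex 10. MgBr2·OEt2 and warming then induce the same 1,2-shift, and the fallback rejoins the route at 11.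

3. Step 7. The thermally fragile 1-bromovinyllithium may decompose before the hindered benzylic boronate captures it, or the boronate complex may protodeboronate. The fallback replaces the alkynylation by a one-carbon homologation and a Corey–Fuchs sequence, and sets out from 11. Matteson homologation with chloromethyllithium (BrCH2Cl, n-BuLi, THF, −78 °C → rt; 1,2-shift with retention) should give the primary boronate F5. Oxidation (NaBO3·4H2O, THF/H2O) gives the primary alcohol F6, and Dess–Martin oxidation gives the α-aryl aldehyde F7, whose enolisation is disfavoured by the two ortho substituents. Ramirez olefination (CBr4, PPh3, Et3N) gives the dibromoalkene F8. Treatment with n-BuLi (2.2 equiv, THF, −78 °C; Fritsch–Buttenberg–Wiechell rearrangement) gives lithium acetylide 15, which is silylated with TMSCl. The fallback rejoins the route at 16.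

**Further compounds**
F1 | step 17 | (3S,4R)-1,1-dibromo-4-(tert-butyldimethylsilyloxy)-4-{4-[(R)-7-(tert-butyldimethylsilyloxy)hept-1-yn-3-yl]-3,5-bis(methoxymethoxy)phenyl}-3-methylbut-1-ene | C#C[C@@H](CCCCO[Si](C)(C)C(C)(C)C)c1c(OCOC)cc(cc1OCOC)[C@H](O[Si](C)(C)C(C)(C)C)[C@@H](C)C=C(Br)Br
F2 | step 17 | linear head-to-tail dimer with a trimethylsilyl alkyne at the benzylic end and a 1,1-dibromoalkene at the CH(CH3) end | C[Si](C)(C)C#C[C@@H](CCCCO[Si](C)(C)C(C)(C)C)c1c(OCOC)cc(cc1OCOC)[C@H](O[Si](C)(C)C(C)(C)C)[C@@H](C)C#CC#C[C@@H](CCCCO[Si](C)(C)C(C)(C)C)c2c(OCOC)cc(cc2OCOC)[C@H](O[Si](C)(C)C(C)(C)C)[C@@H](C)C=C(Br)Br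
F3 | step 17 | linear head-to-tail dimer with a trimethylsilyl alkyne at the benzylic end and a 1-bromoalkyne at the CH(CH3) end | C[Si](C)(C)C#C[C@@H](CCCCO[Si](C)(C)C(C)(C)C)c1c(OCOC)cc(cc1OCOC)[C@H](O[Si](C)(C)C(C)(C)C)[C@@H](C)C#CC#C[C@@H](CCCCO[Si](C)(C)C(C)(C)C)c2c(OCOC)cc(cc2OCOC)[C@H](O[Si](C)(C)C(C)(C)C)[C@@H](C)C#CBr
F4 | step 6 | (R)-5-(tert-butyldimethylsilyloxy)-1-(4,4,5,5-tetramethyl-1,3,2-dioxaborolan-2-yl)pentyl N,N-diisopropylcarbamate | CC(C)N(C(C)C)C(=O)O[C@@H](CCCCO[Si](C)(C)C(C)(C)C)B1OC(C)(C)C(C)(C)O1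
F5 | step 7 | (S)-2-{6-(tert-butyldimethylsilyloxy)-2-[4-(dimethoxymethyl)-2,6-bis(methoxymethoxy)phenyl]hexyl}-4,4,5,5-tetramethyl-1,3,2-dioxaborolane | CC1(C)OB(OC1(C)C)C[C@@H](CCCCO[Si](C)(C)C(C)(C)C)c2c(OCOC)cc(C(OC)OC)cc2OCOC
F6 | step 7 | (S)-6-(tert-butyldimethylsilyloxy)-2-[4-(dimethoxymethyl)-2,6-bis(methoxymethoxy)phenyl]hexan-1-ol | OC[C@@H](CCCCO[Si](C)(C)C(C)(C)C)c1c(OCOC)cc(C(OC)OC)cc1OCOC
F7 | step 7 | (S)-6-(tert-butyldimethylsilyloxy)-2-[4-(dimethoxymethyl)-2,6-bis(methoxymethoxy)phenyl]hexanal | O=C[C@@H](CCCCO[Si](C)(C)C(C)(C)C)c1c(OCOC)cc(C(OC)OC)cc1OCOC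
F8 | step 7 | (R)-1,1-dibromo-7-(tert-butyldimethylsilyloxy)-3-[4-(dimethoxymethyl)-2,6-bis(methoxymethoxy)phenyl]hept-1-ene | BrC(Br)=C[C@@H](CCCCO[Si](C)(C)C(C)(C)C)c1c(OCOC)cc(C(OC)OC)cc1OCOC
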